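(The data are calculated on assumed constants; scatter was added.)

I decided to judge the new flasks by one ratio read from the delta run, because an excess depends on how the two products compare and not on how fast either forms.

| flask | left-handed substrate | right-handed substrate | gas | free catalyst | remark | time |
|---|---|---|---|---|---|---|
| gamma | 1.5 M | 1.5 M | 200 mM (held) | 0.94 mol% | run made earlier |  |
| delta | 1.5 M | 1.5 M | 200 mM (held) | 18 mol% | run made earlier |  |
| ochre | 1.5 M | 1.5 M | 200 mM (held) | 1.2 mol% |  | 6.0 min |
| amber | 1.5 M | 1.5 M | 200 mM (held) | 2.5 mol% |  | 6.0 min |
| blue | 1.5 M | 1.5 M | 200 mM (held) | 5 mol% |  | 6.0 min |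
| violet | 1.5 M | 1.5 M | 200 mM (held) | 10 mol% |  | 6.0 min |
| red | 1.5 M | 1.5 M | 200 mM (held) | 20 mol% |  | 6.0 min |

| run | time / min | left-handed product / % | right-handed product / % |
|---|---|---|---|
| gamma | 0.167 | 0.3 | 0 |
| gamma | 0.500 | 0 | 0.3 |
| gamma | 0.833 | 0.2 | 0 |
| gamma | 1.33 | 0.3 | 0 |
| gamma | 2.00 | 0 | 0.4 |
| gamma | 2.50 | 0 | 0 |
| gamma | 3.00 | 0 | 0.3 |
| delta | 0.167 | 0 | 0.6 |
| delta | 0.500 | 0.8 | 0.5 |
| delta | 0.833 | 1.3 | 0.6 |
| delta | 1.33 | 1.2 | 0.8 |
| delta | 2.00 | 2.8 | 1.6 |
| delta | 2.50 | 2.9 | 1.7 |
| delta | 3.00 | 4.2 | 3.0 |

(scatter of a reading: 0.3 percentage points)

1. excess of left-handed product over right-handed product at the end for ochre, amber, blue, violet, red, in this order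
2. the course of these numbers from the first flask to the last (hardly changes / rises all the way / rises, then falls / falls all the way / falls, then rises)

- free catalyst is single-handed; left-handed substrate and right-handed substrate are mirror images of each other, charged as a racemate, each of them at the stated concentration
- at the start none of the gas is in solution
- an excess is the difference of the two amounts in percent of their sum
- "hardly changes" means that all values lie within two and a half points (for a concentration: within two and a half percent of the largest)

The gamma readings reach 0.4% against a scatter of 0.3 percentage points, so they say nothing about handedness. From the delta run I took 1.50 as the split, the sum of its left-handed product readings divided by the sum of its right-handed ones; this is a reading of the selectivity factor. That split means an excess of 20.0%. A shortage that slows both products by the same factor leaves the split unchanged. The delta run, at 18 mol%, also stands close to red, at 20 mol%, so any shortage of gas at high loading that acts differently on the two products is already inside its split. I expected a flat row, but as an assumption: it holds if a shortage slows both products by the same factor, and the gamma run could not test that at low loading.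

The forecast was 20%, 20%, 20%, 20% and 19%, so hardly changes, with the caution that “Gas starvation at high loading could shift selectivity”.

The flasks gave 22.8%, 22.5%, 22.2%, 21.8% and 21.7%, so hardly changes.

    free catalyst + left-handed substrate ⇌ catalyst intermediate A (K = 0.790 /M, k = 330 /M/min)
    free catalyst + right-handed substrate ⇌ catalyst intermediate B (K = 1.40 /M, k = 11.0 /M/min)
    reagent + catalyst intermediate A → free catalyst + left-handed product (k = 8.00 /M/min)
    reagent + catalyst intermediate B → free catalyst + right-handed product (k = 3.00 /M/min)
    gas ⇌ reagent, rate k5*(csat - [reagent]) (kL = 0.740 /min)

Both product steps are first order in reagent, and [reagent] drops out of their ratio. At the end red held 0.0834 M and ochre 0.182 M, yet the split was 1.55 in red and 1.59 in ochre, against the 1.50 carried from delta. The split held because catalyst intermediate B can fall back to free catalyst and right-handed substrate. With that step taken away, the excess in red went from 21.7% to −85.5%, and in ochre from 22.8% to −82.2%.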